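**Remark on the chemistry:** the target is read as the 3,4,5-trigallate of natural (−)-quinic acid. Quinic acid numbering is used throughout, also for open-chain precursors: C1 carries OH and the carboxyl group, C3 and C4 carry the cis oxygens, C5 carries the oxygen trans to that on C4 and cis to the carboxyl group, and C6 is the CH2 between C5 and C1.

## The problem

Compound 20 is a single cyclohexane ring in which C1 is quaternary (OH and CO2H), C3, C4 and C5 are contiguous carbinol carbons each esterified with gallic acid, and C2 and C6 are methylenes; the only C–C bonds to be made are those of the ring and the one to the carboxyl carbon. Four stereocentres must be set: the C3 and C4 oxygens are cis, the C5 oxygen is trans to the C4 oxygen, and the C1 hydroxyl lies on the face of the C3 and C4 oxygens, so that the carboxyl group is cis to the C5 oxygen. The cis C3/C4 diol is the natural controlling element: tied up as a cis-fused dioxolane it fixes the chair (C3–O axial, C4–O equatorial), and the quinic arrangement at C5 and C1 is then the one with the larger groups equatorial, which can be reached under equilibrium conditions. The galloyl esters are base-labile and migrate between neighbouring hydroxyls, the free pyrogallol units oxidise readily in basic aerated media, and the tertiary α-hydroxy acid can lactonise onto a free C5 hydroxyl. The gallates are therefore introduced late as their benzyl ethers, and everything is unmasked in one neutral hydrogenolysis. The three secondary hydroxyls are not equivalent (C5 lies outside the cis-diol, C3 is axial, C4 is central and flanked on both sides), and the tertiary C1 hydroxyl must stay free through all acylations. The feature that permits a short ring construction is C6, a bare CH2 flanked by the two carbinol carbons C1 and C5: it can be supplied by nitromethane acting as a one-carbon dinucleophile towards a C5 aldehyde and a C1 keto ester on one five-carbon chain, the nitro group being removed afterwards.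

## Retrosynthesis

**Ten benzyl C–O bonds.** The acid 20 is traced to its perbenzylated form 19 (nine benzyl ethers, one benzyl ester). A benzyl ester at C1 is preferred over an alkyl ester because no hydrolysis could be done in the presence of three gallates. The forward reaction is one neutral hydrogenolysis.

**The ester bonds at C4 and C3.** Triester 19 is cut at the C4–O acyl bond into diester 18 and tribenzylgallic acid 15, and 18 at the C3–O acyl bond into diol monoester 17 and a second molecule of 15. Acylating late keeps the aryl esters out of every basic or reductive C–C bond-forming step. Placing the two esters one after the other lets each hydroxyl be driven with about one equivalent of acid, so that forcing conditions are needed only for the last, central hydroxyl. The cost is one operation more than a double acylation. Each forward step must spare the tertiary C1 hydroxyl.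

**The acetonide and the ester bond at C5.** Diol 17 comes from its 3,4-acetonide 16, and 16 is cut at the C5–O acyl bond into alcohol 14 and a third molecule of 15. In 14 the C5 hydroxyl is the only free secondary hydroxyl, so the first gallate is placed without any question of selectivity. Esterifying C5 before the acetonide is removed also blocks the only hydroxyl that could lactonise onto the benzyl ester.

**C6–H.** Alcohol 14 comes from the 6-nitro compound 13 by replacing C6–NO2 with C6–H. Putting a nitro group on C6 turns an unfunctionalised methylene into a carbon that can form two bonds as a nucleophile. The forward step is a radical denitration, which must be run before any acylation because β-nitro esters eliminate under base.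

**C5–C6 and C1–C6 (key disconnection).** Nitrocyclohexane 13 is opened at both bonds to C6, giving keto ester aldehyde 10 and nitromethane 11; the open-chain nitro alcohol 12 lies between them. Cutting only one ring bond (an aldol or an alkylation at C1) would leave the quaternary centre to be built separately. Cutting both removes the only ring carbon without a heteroatom in the target and exposes a 1,5-dicarbonyl chain whose ends already have the oxidation level of the C1 and C5 carbinols. Precursor 10 has two stereocentres instead of five and no ring other than the protecting group. The forward reaction must close the ring without eliminating the C3 oxygen and let C1, C5 and C6 equilibrate to the all-equatorial arrangement.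

**The two carbonyl groups of 10.** The aldehyde is traced to a vinyl group (through ozonide 9) and the ketone to a dithiane, giving first alkene 8 and then dithiane ester 7. Both carbonyls of 10 are β-oxygenated and base-sensitive, so they are kept masked and released one after the other under neutral conditions (trivalent iodine, then ozone). The dithiane must go first because it would not survive ozone.

**C1–C2.** Dithiane 7 is cut between C1 and C2 into the primary triflate 6 and benzyl 1,3-dithiane-2-carboxylate 5, which is made from the commercial acid 4. The dithiane ester carries C1 and the carboxyl carbon as an acyl anion equivalent at the right oxidation level. An olefination route to the keto ester would need an epimerisable α-alkoxy aldehyde at this position. The forward step is an SN2 reaction at a β-oxygenated primary carbon, hence the triflate.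

**The four-carbon chiral piece.** Triflate 6 comes from alcohol 3, which comes from lactol 2 by methylenation, and 2 from 2,3-O-isopropylidene-D-erythronolactone 1. In 1 the two chain ends are already different: the lactone carbonyl becomes C5 and the CH2O carbon becomes C2. The cis-dioxolane delivers C3 and C4 with the correct absolute configuration, and no stereocentre has to be created before the key step.

## Roads not taken

Alternative 1: The ring is cut at C1–C6 of the cyclohexene acid A1 (1-benzyloxy-3-silyloxycyclohex-4-ene-1-carboxylic acid). In the forward direction O-silylation of the enolate of the 5,6-cis vinyl δ-lactone A2 triggers an Ireland–Claisen rearrangement through the boat-like transition state imposed by the lactone ring, contracting it to the carbocycle.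

- Merits: the quaternary C1 is set irreversibly by chirality transfer from the lactone carbinol carbon. The C4=C5 double bond is placed for the two missing oxygens. The C1 oxygen arrives as a benzyl ether that would stay protected during galloylation and fall in the final hydrogenolysis. In that last respect it is better than the chosen plan, where the C1 hydroxyl of 14 and of the esters 16 to 19 is free and must be spared by reactivity alone.
- Weak points: A2 needs its own multistep asymmetric synthesis with two defined centres. The rearrangement makes one C–C bond and one stereocentre. The C4 and C5 oxygens must then be added as a trans-diol with the correct facial and regiochemical sense on a flexible cyclohexene (epoxidation and opening), followed by esterification and silyl removal.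
- Comparison: the chosen plan buys C3 and C4, forms two ring bonds and three stereocentres in one step, and needs no oxidation of the ring afterwards. Its key step, however, depends on equilibration and not on a stereospecific rearrangement.

Alternative 2: The ring is cut at C1–C2 and C1–C6. The pentitol-derived 1,5-diiodide A4 alkylates 1,3-dithiane A5 twice at its C2 to give the spiro dithiane A3.

- Merits: all three secondary carbinols come from the chiral pool in protected form. Both chain ends react with the same carbon, so there is no regiochemical question. The carbocycle is reached in very few steps.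
- Weak points: each alkylation is an SN2 reaction at a β-alkoxy primary iodide and competes with elimination, and the second has to use a hindered 2-alkyl dithiane anion. More seriously, C1 enters without its hydroxyl, its carboxyl carbon or its configuration. Unmasking the dithiane of A3 would expose a C1 carbonyl with β-alkoxy groups on both sides, which is prone to elimination. The carboxyl carbon would then have to be added with facial control from centres that differ only in orientation, so an epimer mixture at C1 is to be expected. The methoxymethyl ethers also need acid for removal.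
- Comparison: this road reaches a six-membered ring faster than the chosen plan but leaves the hardest centre open. In the chosen plan the ring-forming step itself installs C1 with both substituents under thermodynamic control.

Alternative 3: The ring is cut at C1–C6 and C2–C3. Buta-1,3-diene A8 adds in a Diels–Alder reaction to the chiral 5-methylene-1,3-dioxolan-4-one A7, from the face opposite the tert-butyl group, to give the spiro adduct A6.

- Merits: A6 carries the complete C1 centre in enantioenriched form from very cheap materials. The downstream chemistry is the classical one for this skeleton: halolactonisation onto C5, elimination to the C3=C4 alkene, and cis-dihydroxylation from the face opposite the lactone bridge. Each of these operations has close precedent and reliable substrate control. In certainty of the individual steps this road is better than the chosen plan.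
- Weak points: all three secondary oxygens are introduced after ring formation, one operation at a time. A8 is a gas and the captodative dienophile A7 is sluggish, so pressure and heat are needed. The sequence ends at a bridged lactone or a free acid, which must still be opened and benzylated before galloylation, and it meets the same free tertiary hydroxyl as the chosen plan. The overall length is about the same or slightly greater.
- Comparison: the chosen plan takes C3 and C4 from the chiral pool, sets the ring and the remaining stereocentres in one step, and arrives directly at the benzyl ester acetonide 14. The price is a key step that is less secure than a Diels–Alder reaction.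

Key step: step 8

## Route

Step 1
Reactants: 1 2,3-O-isopropylidene-D-erythronolactone
Product: 2 2,3-O-isopropylidene-D-erythrofuranose (lactol, anomeric mixture)
Conditions: i-Bu2AlH (1.1 equiv), CH2Cl2, −78 °C; aq. potassium sodium tartrate work-up
Reagents that add atoms: none
Why: Partial reduction of a γ-lactone to the lactol with i-Bu2AlH is standard; the tetrahedral aluminium hemiacetal persists at −78 °C, so over-reduction to the meso diol is avoided and the two dioxolane stereocentres are untouched.

Step 2
Reactants: 2 2,3-O-isopropylidene-D-erythrofuranose
Product: 3 [(4R,5S)-2,2-dimethyl-5-vinyl-1,3-dioxolan-4-yl]methanol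
Conditions: Ph3PCH3Br (2.5 equiv), KOtBu (2.4 equiv), THF, 0 °C → rt
Reagents that add atoms: methyltriphenylphosphonium bromide, C[P+](c1ccccc1)(c1ccccc1)c1ccccc1.[Br-]
Why: Wittig methylenation of the lactol through its open hydroxy aldehyde form; the excess ylide covers the equivalent consumed by the hydroxyl, and the resulting vinyl group is a masked C5 aldehyde while the freed primary alcohol is the future C2.

Step 3
Reactants: 4 1,3-dithiane-2-carboxylic acid
Product: 5 benzyl 1,3-dithiane-2-carboxylate
Conditions: BnBr, KHCO3, DMF, rt
Reagents that add atoms: benzyl bromide, BrCc1ccccc1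
Why: SN2 O-alkylation of the carboxylate under a weak base that cannot deprotonate the dithiane C–H; the benzyl ester is chosen so that it is cleaved in the final hydrogenolysis.

Step 4
Reactants: 3 [(4R,5S)-2,2-dimethyl-5-vinyl-1,3-dioxolan-4-yl]methanol
Product: 6 [(4R,5S)-2,2-dimethyl-5-vinyl-1,3-dioxolan-4-yl]methyl trifluoromethanesulfonate
Conditions: Tf2O, pyridine, CH2Cl2, −30 °C; cold aqueous work-up, used at once
Reagents that add atoms: trifluoromethanesulfonic anhydride, O=S(=O)(OS(=O)(=O)C(F)(F)F)C(F)(F)F
Why: Sulfonylation of the primary alcohol; the strongest practical leaving group is taken because the carbon is β-oxygenated and the nucleophile of step 5 is a stabilised, hindered carbanion.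

Step 5
Reactants: 6 [(4R,5S)-2,2-dimethyl-5-vinyl-1,3-dioxolan-4-yl]methyl trifluoromethanesulfonate; 5 benzyl 1,3-dithiane-2-carboxylate
Product: 7 benzyl 2-{[(4R,5S)-2,2-dimethyl-5-vinyl-1,3-dioxolan-4-yl]methyl}-1,3-dithiane-2-carboxylate
Conditions: 5, LiN(SiMe3)2, THF, −78 °C; then 6, DMPU, −78 → 0 °C
Reagents that add atoms: none
Why: SN2 alkylation of the ester-stabilised dithiane carbanion (an acyl anion equivalent, the usual entry to 3-deoxy-2-ulosonic esters from sugar-derived primary electrophiles) forms the C1–C2 bond; no stereocentre is created and the dioxolane centres carry no acidic hydrogen.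

Step 6
Reactants: 7 benzyl 2-{[(4R,5S)-2,2-dimethyl-5-vinyl-1,3-dioxolan-4-yl]methyl}-1,3-dithiane-2-carboxylate
Product: 8 benzyl 3-[(4R,5S)-2,2-dimethyl-5-vinyl-1,3-dioxolan-4-yl]-2-oxopropanoate
Conditions: PhI(OCOCF3)2 (1.5 equiv), NaHCO3, MeCN/H2O (9:1), 0 °C
Reagents that add atoms: water, O
Why: Oxidative dithioacetal hydrolysis with a trivalent iodine reagent (S-activation, ring opening, capture by water) gives the α-keto ester; the bicarbonate buffer protects the acetonide, and the terminal alkene and the benzyl ester are inert to the reagent.

Step 7
Reactants: 8 benzyl 3-[(4R,5S)-2,2-dimethyl-5-vinyl-1,3-dioxolan-4-yl]-2-oxopropanoate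
Product: 10 benzyl 3-[(4R,5R)-5-formyl-2,2-dimethyl-1,3-dioxolan-4-yl]-2-oxopropanoate, via secondary ozonide 9 (not isolated)
Conditions: O3, CH2Cl2, −78 °C (indicator-controlled); then Me2S, −78 °C → rt; crude product used directly
Reagents that add atoms: ozone, [O-][O+]=O
Why: Ozonolysis of the terminal alkene with reductive work-up releases the C5 aldehyde under neutral conditions, so the epimerisable C4 centre and the β-oxygenated keto ester never meet base before the key step; keto and benzyl esters are inert to ozone at −78 °C.

Step 8
Reactants: 10 benzyl 3-[(4R,5R)-5-formyl-2,2-dimethyl-1,3-dioxolan-4-yl]-2-oxopropanoate; 11 nitromethane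
Product: 13 benzyl (6R)-3,4-O-isopropylidene-6-nitroquinate, via open-chain nitro alcohol 12 (not isolated)
Conditions: 11 (1.5 equiv), Et3N (0.2 equiv), THF, 0 °C → rt, left to equilibrate
Reagents that add atoms: none
Why: Triethylamine generates the nitronate of 11, which adds to the aldehyde carbon C5 of 10 (first nitroaldol, C5–C6) to give 12, whose secondary nitronate then attacks the highly electrophilic keto ester carbon C1 (second nitroaldol, C1–C6); if the first addition occurs at the keto ester instead, the same ring results. The closest known reaction type is the nitromethane cyclisation of 1,5-dialdehydes to 2-nitrocyclohexane-1,3-diols, combined with the amine-catalysed Henry addition to α-keto esters. The six-membered ring closes in a 6-(enolexo)-exo-trig mode, a favoured closure in which the nitronate C=N lies outside the new ring and the attacked C=O is exocyclic. C5, C6 and C1 are set under thermodynamic control, because both nitroaldol steps are reversible and C6 epimerises through its nitronate: in the chair fixed by the cis-fused dioxolane (C3–O axial, C4–O equatorial) the C5 hydroxyl settles equatorial and trans to the C4 oxygen, since an axial C5 hydroxyl would be syn-axial to the C3 oxygen. The nitro group at C6 settles equatorial, trans to the C5 hydroxyl. At C1 the benzyl ester takes the equatorial position and the hydroxyl the axial one, where it can hydrogen-bond to the axial C3 oxygen, whereas the C1 epimer would place the ester syn-axial to that oxygen. The step needs chemoselectivity for nitronate addition over β-elimination of the C3 oxygen from the keto ester enolate and over epimerisation of the aldehyde α-carbon C4; a substoichiometric tertiary amine at 0 °C and the high electrophilicity of both carbonyl groups should secure this, and once C5 is sp3 the C4 centre can no longer epimerise.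

Step 9
Reactants: 13 benzyl (6R)-3,4-O-isopropylidene-6-nitroquinate
Product: 14 benzyl 3,4-O-isopropylidene-(−)-quinate
Conditions: Bu3SnH (4 equiv), 1,1'-azobis(cyclohexanecarbonitrile) (0.3 equiv, in portions), toluene, 110 °C
Reagents that add atoms: none
Why: Radical denitration in a tin hydride chain: Bu3Sn• adds to the nitro group, the adduct fragments to the secondary C6 radical, and this abstracts hydrogen from Bu3SnH; secondary nitro groups flanked by oxygenated carbons are known to require refluxing toluene, C6 becomes a CH2 so its configuration is irrelevant, and C1 and C5 are not involved.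

Step 10
Reactants: 14 benzyl 3,4-O-isopropylidene-(−)-quinate; 15 3,4,5-tris(benzyloxy)benzoic acid
Product: 16 benzyl 3,4-O-isopropylidene-5-O-[3,4,5-tris(benzyloxy)benzoyl]-(−)-quinate
Conditions: 15 (1.2 equiv), DCC (1.3 equiv), DMAP (0.2 equiv), CH2Cl2, rt
Reagents that add atoms: none
Why: Steglich esterification (carbodiimide with DMAP) of the C5 hydroxyl, the only secondary hydroxyl of 14; the tertiary C1 hydroxyl, hindered and deactivated by the geminal ester, is expected to stay free, and no stereocentre is touched.

Step 11
Reactants: 16 benzyl 3,4-O-isopropylidene-5-O-[3,4,5-tris(benzyloxy)benzoyl]-(−)-quinate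
Product: 17 benzyl 5-O-[3,4,5-tris(benzyloxy)benzoyl]-(−)-quinate
Conditions: AcOH/H2O/THF (4:1:1), 50 °C
Reagents that add atoms: none
Why: Acid-catalysed hydrolysis of the isopropylidene acetal; aryl esters, the benzyl ester and benzyl ethers are stable to warm aqueous acetic acid, and with C5 esterified the carboxyl group has no cis hydroxyl onto which it could lactonise. Acyl migration is slow in acid and would in any case be harmless, since all three secondary positions end up carrying the same ester.

Step 12
Reactants: 17 benzyl 5-O-[3,4,5-tris(benzyloxy)benzoyl]-(−)-quinate; 15 3,4,5-tris(benzyloxy)benzoic acid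
Product: 18 benzyl 3,5-bis-O-[3,4,5-tris(benzyloxy)benzoyl]-(−)-quinate
Conditions: 15 (1.05 equiv), DCC (1.1 equiv), DMAP (0.1 equiv), CH2Cl2, 0 °C → rt
Reagents that add atoms: none
Why: Steglich esterification with about one equivalent of acid should acylate the C3 hydroxyl, which has a CH2 on one side, in preference to the central C4 hydroxyl flanked by two oxygenated carbons, one of them carrying the bulky gallate; quinate esters are known to be silylated at O3 and O5 with the central O4 left free, which is the same order of accessibility. Any 4,5-diester formed alongside converges on 19 in step 13 and need not be separated.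

Step 13
Reactants: 18 benzyl 3,5-bis-O-[3,4,5-tris(benzyloxy)benzoyl]-(−)-quinate; 15 3,4,5-tris(benzyloxy)benzoic acid
Product: 19 benzyl 3,4,5-tris-O-[3,4,5-tris(benzyloxy)benzoyl]-(−)-quinate
Conditions: 15 (1.5 equiv), DCC (1.6 equiv), DMAP (0.5 equiv), CH2Cl2, rt → 40 °C
Reagents that add atoms: none
Why: Steglich esterification of the last secondary hydroxyl, the equatorial C4 hydroxyl between two gallates, under more forcing conditions; contiguous per-galloylation of polyols by this method is standard, and the tertiary C1 hydroxyl remains the least reactive site.

Step 14
Reactants: 19 benzyl 3,4,5-tris-O-[3,4,5-tris(benzyloxy)benzoyl]-(−)-quinate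
Product: 20 3,4,5-tri-O-galloyl-(−)-quinic acid (CNP0148451.1)
Conditions: H2 (1 atm), 10% Pd/C, THF/MeOH (1:1), rt
Reagents that add atoms: none
Why: Hydrogenolysis over Pd/C cleaves the nine benzyl ethers and the benzyl ester under neutral conditions, so the aryl esters neither migrate nor hydrolyse and the pyrogallol units never meet base.

## Compound list

1 | 2,3-O-isopropylidene-D-erythronolactone, (3aR,6aR)-2,2-dimethyldihydrofuro[3,4-d][1,3]dioxol-4(3aH)-one | CC1(C)O[C@@H]2COC(=O)[C@@H]2O1 | starting material
2 | 2,3-O-isopropylidene-D-erythrofuranose (lactol, anomeric mixture) | CC1(C)O[C@@H]2COC(O)[C@@H]2O1 | intermediate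
3 | [(4R,5S)-2,2-dimethyl-5-vinyl-1,3-dioxolan-4-yl]methanol | CC1(C)O[C@H](CO)[C@H](C=C)O1 | intermediate
4 | 1,3-dithiane-2-carboxylic acid | OC(=O)C1SCCCS1 | starting material
5 | benzyl 1,3-dithiane-2-carboxylate | O=C(OCc1ccccc1)C1SCCCS1 | intermediate
6 | [(4R,5S)-2,2-dimethyl-5-vinyl-1,3-dioxolan-4-yl]methyl trifluoromethanesulfonate | CC1(C)O[C@H](COS(=O)(=O)C(F)(F)F)[C@H](C=C)O1 | intermediate
7 | benzyl 2-{[(4R,5S)-2,2-dimethyl-5-vinyl-1,3-dioxolan-4-yl]methyl}-1,3-dithiane-2-carboxylate | CC1(C)O[C@H](CC2(C(=O)OCc3ccccc3)SCCCS2)[C@H](C=C)O1 | intermediate
8 | benzyl 3-[(4R,5S)-2,2-dimethyl-5-vinyl-1,3-dioxolan-4-yl]-2-oxopropanoate | CC1(C)O[C@H](CC(=O)C(=O)OCc2ccccc2)[C@H](C=C)O1 | intermediate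
9 | secondary ozonide of 8, a 1,2,4-trioxolan-3-yl group in place of the vinyl group (epimers at the trioxolane carbon; not isolated) | CC1(C)O[C@H](CC(=O)C(=O)OCc2ccccc2)[C@H](C2OCOO2)O1 | intermediate
10 | benzyl 3-[(4R,5R)-5-formyl-2,2-dimethyl-1,3-dioxolan-4-yl]-2-oxopropanoate | O=C[C@@H]1OC(C)(C)O[C@@H]1CC(=O)C(=O)OCc1ccccc1 | intermediate
11 | nitromethane | C[N+](=O)[O-] | starting material
12 | benzyl 3-{(4R,5S)-5-[(1R)-1-hydroxy-2-nitroethyl]-2,2-dimethyl-1,3-dioxolan-4-yl}-2-oxopropanoate (open-chain nitro alcohol; the carbinol epimer that goes on is drawn; not isolated) | O=C(OCc1ccccc1)C(=O)C[C@H]1OC(C)(C)O[C@H]1[C@H](O)C[N+](=O)[O-] | intermediate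
13 | benzyl (6R)-3,4-O-isopropylidene-6-nitroquinate (nitro trans to the 5-OH and trans to the ester; 1-OH, 3-O and 4-O on one face) | O[C@@]1(C(=O)OCc2ccccc2)C[C@H]2OC(C)(C)O[C@H]2[C@H](O)[C@H]1[N+](=O)[O-] | intermediate
14 | benzyl 3,4-O-isopropylidene-(−)-quinate | O[C@@]1(C(=O)OCc2ccccc2)C[C@H]2OC(C)(C)O[C@H]2[C@H](O)C1 | intermediate
15 | 3,4,5-tris(benzyloxy)benzoic acid | OC(=O)c1cc(OCc2ccccc2)c(OCc2ccccc2)c(OCc2ccccc2)c1 | starting material
16 | benzyl 3,4-O-isopropylidene-5-O-[3,4,5-tris(benzyloxy)benzoyl]-(−)-quinate | O[C@@]1(C(=O)OCc2ccccc2)C[C@H]2OC(C)(C)O[C@H]2[C@H](OC(=O)c2cc(OCc3ccccc3)c(OCc3ccccc3)c(OCc3ccccc3)c2)C1 | intermediate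
17 | benzyl 5-O-[3,4,5-tris(benzyloxy)benzoyl]-(−)-quinate (3-OH and 4-OH free) | O[C@@]1(C(=O)OCc2ccccc2)C[C@@H](O)[C@@H](O)[C@H](OC(=O)c2cc(OCc3ccccc3)c(OCc3ccccc3)c(OCc3ccccc3)c2)C1 | intermediate
18 | benzyl 3,5-bis-O-[3,4,5-tris(benzyloxy)benzoyl]-(−)-quinate (4-OH free) | O[C@@]1(C(=O)OCc2ccccc2)C[C@@H](OC(=O)c2cc(OCc3ccccc3)c(OCc3ccccc3)c(OCc3ccccc3)c2)[C@@H](O)[C@H](OC(=O)c2cc(OCc3ccccc3)c(OCc3ccccc3)c(OCc3ccccc3)c2)C1 | intermediate
19 | benzyl 3,4,5-tris-O-[3,4,5-tris(benzyloxy)benzoyl]-(−)-quinate | O[C@@]1(C(=O)OCc2ccccc2)C[C@@H](OC(=O)c2cc(OCc3ccccc3)c(OCc3ccccc3)c(OCc3ccccc3)c2)[C@@H](OC(=O)c2cc(OCc3ccccc3)c(OCc3ccccc3)c(OCc3ccccc3)c2)[C@H](OC(=O)c2cc(OCc3ccccc3)c(OCc3ccccc3)c(OCc3ccccc3)c2)C1 | intermediate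
20 | 3,4,5-tri-O-galloyl-(−)-quinic acid | O=C(O[C@@H]1C[C@](O)(C(=O)O)C[C@@H](OC(=O)c2cc(O)c(O)c(O)c2)[C@H]1OC(=O)c1cc(O)c(O)c(O)c1)c1cc(O)c(O)c(O)c1 | target

## Step count and risks

Total step count: 14. Longest linear sequence: 13 steps (steps 1, 2 and 4–14, from lactone 1); step 3 is a one-step side branch.

**Step 8 (key step).** The amine may deprotonate the keto ester at C2 or the aldehyde at C4 faster than the nitronate adds. That would cause β-elimination of the C3 oxygen with opening of the acetonide, or epimerisation at C4. Equilibration at C1 and C5 may also stay incomplete and leave epimer mixtures, or two molecules of nitromethane may add without ring closure.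

The fallback separates the two nitroaldol events so that the doubly activated compound 10 is never formed. It sets out from 8. Nitromethane is added to the keto ester alone (Et3N, catalytic) to give the tertiary nitro alcohol benzyl 3-[(4R,5S)-2,2-dimethyl-5-vinyl-1,3-dioxolan-4-yl]-2-hydroxy-2-(nitromethyl)propanoate F1. Ozonolysis with Me2S work-up turns the vinyl group into the aldehyde benzyl 3-[(4R,5R)-5-formyl-2,2-dimethyl-1,3-dioxolan-4-yl]-2-hydroxy-2-(nitromethyl)propanoate F2. A catalytic base then closes the ring by intramolecular nitroaldol addition, a known route to nitrocyclohexanols, and the same equilibration applies, C1 through the reversible addition to the keto ester. The fallback rejoins the route at 13.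

**Step 5.** Displacement by the stabilised, hindered dithiane carbanion at the β-oxygenated primary carbon may be slower than decomposition of the triflate or its elimination to an exocyclic enol ether.

The fallback makes the C1–C2 bond with a more reactive nucleophile and adds the carboxyl carbon afterwards. It sets out from 6, which is treated with 2-lithio-1,3-dithiane, made from 1,3-dithiane (the compound labelled A5 below) and n-BuLi. This Corey–Seebach alkylation gives 2-{[(4R,5S)-2,2-dimethyl-5-vinyl-1,3-dioxolan-4-yl]methyl}-1,3-dithiane F3. A second lithiation (n-BuLi, THF, −30 °C) and acylation with benzyl chloroformate at −78 °C rejoin the route at 7.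

**Step 9.** At 110 °C the free β-nitro alcohol may undergo retro-nitroaldol ring opening or dehydration before the slow homolysis of the secondary C–N bond, and partial reduction at nitrogen may compete.

The fallback removes the free hydroxyls first. It sets out from 13, which is silylated with Et3SiOSO2CF3 and 2,6-lutidine to give benzyl 3,4-O-isopropylidene-6-nitro-1,5-bis-O-(triethylsilyl)quinate F4. This compound cannot fragment by retro-nitroaldol. Tin hydride denitration gives benzyl 3,4-O-isopropylidene-1,5-bis-O-(triethylsilyl)quinate F5. HF·pyridine in THF then removes both silyl ethers and leaves the acetonide and the benzyl ester in place, so the route is rejoined at 14.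

**Step 12.** The carbodiimide acylation may discriminate poorly between the C3 and C4 hydroxyls and may run on to the triester while diol remains, so that a mixture of esterification levels has to be separated or carried forward with an uncertain acid stoichiometry.

The fallback directs the second gallate by tin activation, which allows only one acylation per diol. It sets out from 17, which is heated with Bu2SnO in toluene with azeotropic removal of water to give benzyl 3,4-O-(dibutylstannanediyl)-5-O-[3,4,5-tris(benzyloxy)benzoyl]quinate F6. Separately, acid 15 is converted with oxalyl chloride and catalytic DMF into 3,4,5-tris(benzyloxy)benzoyl chloride F7. Addition of F7 to F6 at rt should acylate the equatorial oxygen, as is known for stannylene acetals of cis-diols in pyranosides, and give benzyl 4,5-bis-O-[3,4,5-tris(benzyloxy)benzoyl]quinate F8. The remaining axial C3 hydroxyl of F8 is then esterified with 15 under the conditions of step 13, and the route is rejoined at 19.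

## Further compounds

F1 | step 8 | benzyl 3-[(4R,5S)-2,2-dimethyl-5-vinyl-1,3-dioxolan-4-yl]-2-hydroxy-2-(nitromethyl)propanoate (epimers at the carbinol carbon) | CC1(C)O[C@H](CC(O)(C[N+](=O)[O-])C(=O)OCc2ccccc2)[C@H](C=C)O1
F2 | step 8 | benzyl 3-[(4R,5R)-5-formyl-2,2-dimethyl-1,3-dioxolan-4-yl]-2-hydroxy-2-(nitromethyl)propanoate (epimers at the carbinol carbon) | CC1(C)O[C@H](CC(O)(C[N+](=O)[O-])C(=O)OCc2ccccc2)[C@H](C=O)O1
F3 | step 5 | 2-{[(4R,5S)-2,2-dimethyl-5-vinyl-1,3-dioxolan-4-yl]methyl}-1,3-dithiane | CC1(C)O[C@H](CC2SCCCS2)[C@H](C=C)O1
F4 | step 9 | benzyl 3,4-O-isopropylidene-6-nitro-1,5-bis-O-(triethylsilyl)quinate | CC[Si](CC)(CC)O[C@@]1(C(=O)OCc2ccccc2)C[C@H]2OC(C)(C)O[C@H]2[C@H](O[Si](CC)(CC)CC)[C@H]1[N+](=O)[O-]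
F5 | step 9 | benzyl 3,4-O-isopropylidene-1,5-bis-O-(triethylsilyl)quinate | CC[Si](CC)(CC)O[C@@]1(C(=O)OCc2ccccc2)C[C@H]2OC(C)(C)O[C@H]2[C@H](O[Si](CC)(CC)CC)C1
F6 | step 12 | benzyl 3,4-O-(dibutylstannanediyl)-5-O-[3,4,5-tris(benzyloxy)benzoyl]quinate | O[C@@]1(C(=O)OCc2ccccc2)C[C@H]2O[Sn](CCCC)(CCCC)O[C@H]2[C@H](OC(=O)c2cc(OCc3ccccc3)c(OCc3ccccc3)c(OCc3ccccc3)c2)C1
F7 | step 12 | 3,4,5-tris(benzyloxy)benzoyl chloride | ClC(=O)c1cc(OCc2ccccc2)c(OCc2ccccc2)c(OCc2ccccc2)c1
F8 | step 12 | benzyl 4,5-bis-O-[3,4,5-tris(benzyloxy)benzoyl]quinate (3-OH free) | O[C@@]1(C(=O)OCc2ccccc2)C[C@@H](O)[C@@H](OC(=O)c2cc(OCc3ccccc3)c(OCc3ccccc3)c(OCc3ccccc3)c2)[C@H](OC(=O)c2cc(OCc3ccccc3)c(OCc3ccccc3)c(OCc3ccccc3)c2)C1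
A1 | alternative 1 | 1-benzyloxy-3-(tert-butyldimethylsilyloxy)cyclohex-4-ene-1-carboxylic acid (benzyloxy and silyloxy groups cis) | OC(=O)[C@]1(OCc2ccccc2)C[C@@H](O[Si](C)(C)C(C)(C)C)C=CC1
A2 | alternative 1 | 3-benzyloxy-5-(tert-butyldimethylsilyloxy)-6-vinyltetrahydro-2H-pyran-2-one (5,6-cis; either epimer at C3) | O=C1O[C@H](C=C)[C@H](O[Si](C)(C)C(C)(C)C)CC1OCc1ccccc1
A3 | alternative 2 | 8,9,10-tris(methoxymethoxy)-1,5-dithiaspiro[5.5]undecane (8,10-trans) | S1CCCSC12C[C@@H](OCOC)C(OCOC)[C@H](OCOC)C2
A4 | alternative 2 | 1,5-dideoxy-1,5-diiodo-2,3,4-tris-O-(methoxymethyl)-D-arabinitol | IC[C@@H](OCOC)C(OCOC)[C@H](OCOC)CI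
A5 | alternative 2 | 1,3-dithiane | C1CSCSC1
A6 | alternative 3 | 2-tert-butyl-1,3-dioxaspiro[4.5]dec-7-en-4-one (single enantiomer as drawn) | CC(C)(C)[C@@H]1O[C@]2(CCC=CC2)C(=O)O1
A7 | alternative 3 | 2-tert-butyl-5-methylene-1,3-dioxolan-4-one (acetal carbon configured as in A6) | CC(C)(C)[C@@H]1OC(=C)C(=O)O1
A8 | alternative 3 | buta-1,3-diene | C=CC=C
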